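| flask | starting material | reagent | base | remark | time |
|---|---|---|---|---|---|
| east | 1 mM | 1 mM | 0.10 mM | run made earlier |  |
| north-east | 1.4 mM | 1 mM | 0.10 mM | run made earlier |  |
| north | 2.2 mM | 1 mM | 0.10 mM | run made earlier |  |
| amber | 1.0 mM | 1.00 mM (in portions, 3, over 30 s) | 0.100 mM | first portion at the start, last at 30 s | 2.5 min |
| teal | 1.0 mM | 1.00 mM | 0.100 mM | everything together at the start | 2.5 min |
| red | 1.0 mM (fed, over 30 s) | 1.00 mM | 0.100 mM | all else is in the flask from the start; the feed brings no volume worth counting | 2.5 min |
| blue | 1.0 mM | 1.00 mM (fed, over 30 s) | 0.100 mM | all else is in the flask from the start; the feed brings no volume worth counting | 2.5 min |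

- east (time / s: product / %, starting material / %): 12.0: 1, 99; 30.0: 4, 96; 60.0: 6, 97; 90.0: 9, 94
- north-east (time / s: product / %, starting material / %): 12.0: 0, 98; 30.0: 5, 97; 60.0: 5, 94; 90.0: 8, 94
- north (time / s: product / %, starting material / %): 10.0: 0, 100; 15.0: 1, 99; 40.0: 3, 97; 90.0: 37, 60

(readings scatter by 1.5 percentage points)

- a reading or a percentage of product counts all its forms, free or not

- the best flask by amount of product, in percent of the starting material charged; "all alike" if 1.5 percentage points covers them all (amber / teal / red / blue / all alike)
- amount of product at the end, in percent of the starting material charged, amber
- amount of product at the end, in percent of the starting material charged, teal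
- amount of product at the end, in percent of the starting material charged, red
- amount of product at the end, in percent of the starting material charged, blue

**One step fails.** East and north-east read 9% and 8% at 90.0 s, which suggests a step first order in starting material; a one-step world of that order, with reagent charged alike, puts east and north at nearly the same fraction of the charge after that time. Yet north reads 37%, more than the 9% of east. At 40.0 s, north still reads 3%, less than its base share of 4.55%, the base charged as a fraction of the starting material charged.

**The clock.** East reads a background pace of 0.00100 s⁻¹, as a fraction of the charge. The working picture is that base absorbs a stretch of reaction equal to its share, 10.0% in teal, and that takeoff follows. Base share over background pace gives 100 s for teal: this is the clearance time, an induction time. The same pace gives north 45.5 s, which lies between its readings at 40.0 s and 90.0 s.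

**The hunch.** The hunch that slow addition costs only seconds holds on this reckoning. Amber, red and blue each hold the fed species at half its charge on average over 30 s. If the pace is first order in that species, and no run moved reagent, the clock gains a lag of 15.0 s. Clearance at 115 s leaves these flasks 35.0 s of takeoff, less than the 50.0 s of teal. The reckoning commits to teal first, with amber, red and blue alike.

**The forecast.** It names teal as best, with teal at 23% (15% to 42%) and amber, red and blue each at 16% (11% to 27%). It adds: “The result is very sensitive to timing, but teal is best.”

**The result.** Teal gives 58.4%, amber 16.0%, red 16.2% and blue 16.2%, every form of product counted, so teal stands 35 percentage points above the forecast. With the path through by-product struck out, teal gives 9.96%. The clock, an estimate from one scattered reading, had allowed teal 50.0 s past clearance and amber 35.0 s; above the base share, teal stands at 48 points, more than the 6 points of amber.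

    reagent + product ⇌ idle adduct, settled at all times (K = 32000 L mol⁻¹)
    starting material + reagent + by-product → product + 2 by-product (k = 8.90 × 10⁵ L² mol⁻² s⁻¹)
    base + by-product ⇌ salt, settled at all times (K = 1.70 × 10⁷ L mol⁻¹)
    starting material + reagent → product + by-product (k = 0.780 L mol⁻¹ s⁻¹)

**Leaner flask.** For amber with 0.60 mM of reagent, the clock, with the pace taken in proportion to reagent, puts clearance at 182 s, later than the end at 150 s. That flask gives 5.72%, with 42.8% of its base still free at 2.50 min.

(The earlier runs and the new flask are calculated for substances that don't exist, noise included.)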